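**Remark (assumption):** the target has no stereogenic element. The sp3 centres of intermediates 8, 11, 16, 18 and 20 are racemic and are erased before the end, so the SMILES carry no stereodescriptors except alkene geometry.

## Analysis of the target

The target is a flavone: a benzo ring A fused to a 4-pyranone ring C, which carries a guaiacyl ring B at C2 and a methoxy group on the enol carbon C3. It is achiral, and the prenyl alkene has no E/Z isomerism, so no stereocontrol is needed. All the difficulty is in ring A. Five of its six carbons are substituted and its four oxygens are all different: C5–OH (hydrogen-bonded to C4=O), C7–O-prenyl, C8–OMe and the ring oxygen O1 on C8a; only C6 carries hydrogen. Routes that close ring C from an A-ring phenol must tell apart two ortho hydroxyls of a phloroglucinol-type ketone. This gives the well-known 5,7,8- versus 5,6,7-ambiguity (Wessely–Moser type) and demands a long series of selective protections. The sensitive groups are the O-prenyl ether, which rules out hydrogenolysis, boron halides, strong acid and prolonged strong heating, and the two free phenols; the 4'-OH must be carried under a group removable without acid or hydrogen. The feature that the route exploits is that C5–OH and C8–OMe are para to each other across ring A. Ring A is therefore a mono-methylated hydroquinone with one further alkoxy group (C7) and one hydrogen (C6) between the two oxygens, and its last two carbons, C4a and C8a, are the C5=C6 double bond of a 4-pyranone. This is exactly the substitution pattern produced by thermal ring expansion of a 4-alkenyl-4-methoxy-3-alkoxycyclobutenone.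

## Retrosynthetic reasoning

**22 ⇒ 21 (O–Si).** The last operation is cleavage of the silyl ether at O4' of 21 by a fluoride source. Fluoride leaves the prenyl ether, the three methyl ethers and the chelated 5-OH untouched. The end game is thus one trivial step.

**21 ⇒ 18 (key disconnection; C4a–C5 cut, C5–C8 re-joined).** Ring A of 21 is taken apart completely. C5, C6, C7 and C8 become the four carbons of cyclobutenone 18, and C4a/C8a go back to the C5=C6 bond of a monocyclic 4-pyranone that already carries ring B and the 3-OMe group. This cut is chosen because the para O5/O8 pair, the O7 alkoxy group and the C6 hydrogen map one-to-one onto the ketone, the methoxy carbinol, the vinylogous ester carbon and the vinyl CH of 18. The forward reaction, heating 18, must open the four-membered ring to the dienylketene 19, close ring A onto pyranone C5 to give 20, and tautomerise to the phenol. What is gained is that the 8-OMe/5-OH differentiation and the 6/8 regiochemistry are fixed by connectivity and not by selective chemistry on a phenol.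

**18 ⇒ 16 + 17 (O–CH3).** The tertiary methyl ether of 18 comes from carbinol 16 and iodomethane 17. Methylation before the ring expansion is what makes O8 a methyl ether and O5 a free phenol in 21.

**16 ⇒ 9 + 14 (C8–C8a).** The carbinol carbon of 16 is joined to pyranone C6 by 1,2-addition of lithiopyranone 15, made from pyranone 9 with a hindered lithium amide, to the ketone-like carbonyl of the prenyl semisquarate 14. The cut is placed here because both partners are small and ring-A-free, and because the two carbonyls of 14 differ strongly in electrophilicity.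

**14 ⇒ 12 + 13; 12 ⇒ 10.** The prenyloxy group of 14 is introduced by alkoxy exchange of the isopropyl semisquarate 12 with prenol 13. This puts the prenyl group in from the start and avoids a late selective prenylation. 12 is derived from commercial diisopropyl squarate 10 by mono-reduction to 11 and acid-induced carbonyl transposition.

**9 ⇒ 6 + 7 (pyranone O1–C6 and C3–C4).** Ring C is cut into α-methoxy ketone 6 and the three-carbon acid chloride 7. C-Acylation gives the diketone 8, whose enol oxygen closes the ring by addition–elimination at the ethoxyvinyl carbon. The cut uses the only enolisable position of 6, so no regiochemical question arises.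

**6 ⇒ 3 + 4; 3 ⇒ 1 + 2.** Ketone 6 comes from aryllithium 5, generated from bromide 3, and Weinreb amide 4. Bromide 3 is the silyl ether of commercial phenol 1, made with silyl chloride 2.

## Alternatives that were turned down

**Alternative 1:** the textbook route, cutting C2–C3 and O1–C2 of ring C. Claisen–Schmidt condensation of the fully oxygenated acetophenone A1 with the protected vanillin A2 would give chalcone A3. An Algar–Flynn–Oyamada oxidation would then give flavonol A4, followed by 3-O-methylation and deprotection. It was turned down for three reasons. First, A1 needs four different oxygen substituents on one ring (2-OH, 3-OMe, 4-O-prenyl, 6-O-protected); from a phloroglucinol ketone this costs a nuclear oxidation and several selective protections, about six steps before the first C–C bond. Second, a 6'-alkoxy group on a 2'-hydroxychalcone diverts the alkaline peroxide cyclisation towards aurones, while leaving the 6'-OH free re-opens the 5,7,8/5,6,7 ambiguity. Third, the linear sequence would run to about twelve steps, and ring C is closed by a phenol that first has to be made unique.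

**Alternative 2:** a Dötz benzannulation, cutting C5–C4a, C5–C6 and C7–C8. The chromium carbene complex A5, made from the same lithiated pyranone, would react with the alkoxyalkyne A6. Alkyne and CO insertion followed by electrocyclisation gives the same para OMe/OH pattern. It was turned down because the alkyne substituent normally ends up next to the CO-derived carbon, which would place the alkoxy group at C6 and give the 6-prenyloxy isomer A7, not the 7-isomer. In addition, the allyl alkynyl ether A6 is expected to undergo a [3,3] shift to an allylketene well below the reaction temperature. The route also needs stoichiometric chromium and saves no step over the squarate route, in which regiochemistry is fixed by the two different carbonyls.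

**Alternative 3:** an aryne route, cutting O1–C8a and C4–C4a. Fluoride-induced generation of aryne A9 from silyl triflate A8 in the presence of arylpropiolic acid A10 would add the carboxylate, transfer the acyl group to the ortho carbon and close the ynone to flavone A11. It was turned down because both aryne carbons are flanked by an alkoxy group (C5–O and C8–O), so the distortion that normally directs the nucleophile cancels and A11 would form together with its isomer A12. In addition, A8 is a hexasubstituted benzene that needs many steps, the fluoride would attack silyl protection on ring B, and the 3-OMe group would still have to be introduced afterwards.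

Key step: step 8

## Route

Step 1
Reactants: 1 4-bromo-2-methoxyphenol; 2 chlorotri(propan-2-yl)silane
Product: 3 (4-bromo-2-methoxyphenoxy)tri(propan-2-yl)silane
Conditions: imidazole, DMF, rt
Reagents that add atoms: chlorotri(propan-2-yl)silane (2), CC(C)[Si](Cl)(C(C)C)C(C)C
Why: Standard phenol silylation; the bulky aryl silyl ether should survive organolithiums, LiTMP, TFA and 110 °C and is removed at the end by fluoride without touching the prenyl ether.

Step 2
Reactants: 3 (4-bromo-2-methoxyphenoxy)tri(propan-2-yl)silane; 4 N,2-dimethoxy-N-methylacetamide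
Product: 6 2-methoxy-1-{3-methoxy-4-[tri(propan-2-yl)silyloxy]phenyl}ethan-1-one, via aryllithium 5 (not isolated)
Conditions: n-BuLi, THF, −78 °C; then 4, −78 to 0 °C; dilute aq. HCl work-up
Reagents that add atoms: N,2-dimethoxy-N-methylacetamide (4), COCC(=O)N(C)OC
Why: Bromine–lithium exchange followed by a Weinreb ketone synthesis; the chelated tetrahedral adduct prevents over-addition and delivers the α-methoxy ketone that carries C2, C3 and the 3-OMe group of ring C.

Step 3
Reactants: 6 2-methoxy-1-{3-methoxy-4-[tri(propan-2-yl)silyloxy]phenyl}ethan-1-one; 7 (2E)-3-ethoxyprop-2-enoyl chloride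
Product: 9 3-methoxy-2-{3-methoxy-4-[tri(propan-2-yl)silyloxy]phenyl}-4H-pyran-4-one, via ethoxyvinyl diketone 8 (not isolated)
Conditions: MgBr2·OEt2, i-Pr2NEt, CH2Cl2, 0 °C to rt; then TFA, rt
Reagents that add atoms: (2E)-3-ethoxyprop-2-enoyl chloride (7), CCO/C=C/C(Cl)=O
Why: Soft-enolisation C-acylation of the chelated magnesium enolate of the α-methoxy ketone should give the 1,3-diketone 8; acid then lets the enol oxygen add 6-endo to the β-ethoxy enone and expel ethanol, the usual γ-pyrone closure of a 1,3,5-tricarbonyl equivalent.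

Step 4
Reactants: 10 3,4-di(propan-2-yloxy)cyclobut-3-ene-1,2-dione
Product: 12 3-(propan-2-yloxy)cyclobut-3-ene-1,2-dione, via hydroxycyclobutenone 11 (not isolated)
Conditions: LiAlH(OtBu)3, THF, −78 to 0 °C; then conc. aq. HCl, CH2Cl2, rt
Reagents that add atoms: water, O
Why: The bulky hydride reduces one squarate carbonyl 1,2; acid then ionises the carbinol, water adds at the alkoxy-stabilised allyl cation terminus and isopropanol is lost (1,3-carbonyl transposition), the standard conversion of a squaric diester into a 3-alkoxycyclobutenedione.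

Step 5
Reactants: 12 3-(propan-2-yloxy)cyclobut-3-ene-1,2-dione; 13 3-methylbut-2-en-1-ol
Product: 14 3-[(3-methylbut-2-en-1-yl)oxy]cyclobut-3-ene-1,2-dione
Conditions: 13 (excess), Et3N (cat.), CH2Cl2, rt; isopropanol removed under reduced pressure
Reagents that add atoms: 3-methylbut-2-en-1-ol (13), CC(C)=CCO
Why: Vinylogous transesterification by addition–elimination at the doubly activated alkoxy-bearing carbon, the same alkoxy exchange that squaric esters undergo in alcohols with amine bases; excess prenol and removal of the more volatile isopropanol should drive it, and base catalysis spares the acid-sensitive allylic alcohol.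

Step 6
Reactants: 9 3-methoxy-2-{3-methoxy-4-[tri(propan-2-yl)silyloxy]phenyl}-4H-pyran-4-one; 14 3-[(3-methylbut-2-en-1-yl)oxy]cyclobut-3-ene-1,2-dione
Product: 16 4-hydroxy-4-(5-methoxy-6-{3-methoxy-4-[tri(propan-2-yl)silyloxy]phenyl}-4-oxo-4H-pyran-2-yl)-3-[(3-methylbut-2-en-1-yl)oxy]cyclobut-2-en-1-one, via lithiopyranone 15 (not isolated)
Conditions: lithium 2,2,6,6-tetramethylpiperidide (LiTMP, from 2,2,6,6-tetramethylpiperidine and n-BuLi), THF, −78 °C; then cannulation into 14, THF, −78 °C; AcOH, −78 °C
Reagents that add atoms: 3-[(3-methylbut-2-en-1-yl)oxy]cyclobut-3-ene-1,2-dione (14), CC(C)=CCOC1=CC(=O)C1=O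
Why: The hindered amide should remove the sp2 hydrogen at pyranone C6, α to the ring oxygen and β to the carbonyl, which is the site at which chromones, 4-quinolones and uracils are lithiated. The vinyllithium then adds 1,2 to the ketone-like carbonyl of 14 (the one next to the alkoxy-bearing carbon) and not to the vinylogous ester carbonyl, as is usual for 3-alkoxycyclobutenediones. The new carbinol centre is racemic and is erased in step 8.

Step 7
Reactants: 16 4-hydroxy-4-(5-methoxy-6-{3-methoxy-4-[tri(propan-2-yl)silyloxy]phenyl}-4-oxo-4H-pyran-2-yl)-3-[(3-methylbut-2-en-1-yl)oxy]cyclobut-2-en-1-one; 17 iodomethane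
Product: 18 4-methoxy-4-(5-methoxy-6-{3-methoxy-4-[tri(propan-2-yl)silyloxy]phenyl}-4-oxo-4H-pyran-2-yl)-3-[(3-methylbut-2-en-1-yl)oxy]cyclobut-2-en-1-one
Conditions: MeI (excess), Ag2O, MeCN, rt, dark
Reagents that add atoms: iodomethane (17), CI
Why: Silver-oxide-mediated O-methylation (Purdie type) of the tertiary cyclobutenol under nearly neutral conditions, which does not alkylate the pyranone carbonyl; it fixes the future O8 as a methyl ether, so that the ring expansion gives a mono-protected hydroquinone and not an air-sensitive 5,8-quinol.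

Step 8
Reactants: 18 4-methoxy-4-(5-methoxy-6-{3-methoxy-4-[tri(propan-2-yl)silyloxy]phenyl}-4-oxo-4H-pyran-2-yl)-3-[(3-methylbut-2-en-1-yl)oxy]cyclobut-2-en-1-one
Product: 21 5-hydroxy-3,8-dimethoxy-2-{3-methoxy-4-[tri(propan-2-yl)silyloxy]phenyl}-7-[(3-methylbut-2-en-1-yl)oxy]-4H-chromen-4-one, via dienylketene 19 (not isolated), via ring-fused dienone 20 (not isolated)
Conditions: toluene (degassed), 110 °C
Reagents that add atoms: none
Why: Heating should open the cyclobutenone by a 4π-conrotatory electrocyclic cleavage of the C1–C4 bond; the donor OMe at C4 rotates outward (torquoselectivity of donor groups), which turns the pyranonyl group inward and gives the (Z)-dienylketene 19. The ketene carbon and pyranone C5 then close ring A by a thermal disrotatory 6π-electrocyclisation, formally a 6-endo attack of the nucleophilic enol-ether carbon C5 of the pyranone on the electrophilic ketene carbon, which forms the C4a–C5 bond and dienone 20. Enolisation of 20 aromatises ring A and removes its only sp3 centre (C4a, racemic, no lasting stereocentre); the new 5-OH is held by a hydrogen bond to C4=O. The closest known reaction type is the Moore rearrangement of 4-aryl-, 4-heteroaryl- and 4-alkenyl-4-alkoxycyclobutenones to mono-protected hydroquinones. Regiochemistry needs no selectivity at this stage: C8 carries OMe because it was the carbinol carbon bonded to pyranone C6 (the future C8a), C7 carries the prenyloxy group and C6 the hydrogen because they were C3 and C2 of the four-membered ring, and C5–OH is the former ketone. The selectivities that are needed are outward rotation of OMe, secured electronically, and ring expansion ahead of a [3,3] shift of the prenyl vinyl ether or a ketene–alkene cycloaddition, secured by the polarity-matched 6π closure and by the quaternary carbon that a [3,3] shift would have to create. The precursor contains no benzenoid ring A, so a single isomerisation builds the penta-substituted ring with all four oxygen functions differentiated.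

Step 9
Reactants: 21 5-hydroxy-3,8-dimethoxy-2-{3-methoxy-4-[tri(propan-2-yl)silyloxy]phenyl}-7-[(3-methylbut-2-en-1-yl)oxy]-4H-chromen-4-one
Product: 22 5-hydroxy-2-(4-hydroxy-3-methoxyphenyl)-3,8-dimethoxy-7-[(3-methylbut-2-en-1-yl)oxy]-4H-chromen-4-one
Conditions: tetrabutylammonium fluoride, AcOH, THF, 0 °C
Reagents that add atoms: none
Why: Fluoride-induced desilylation of the aryl silyl ether; the acetic acid buffer keeps the medium mild, and the prenyl ether, the methyl ethers and the chelated 5-OH are inert.

## Compound list

1 | 4-bromo-2-methoxyphenol | COc1cc(Br)ccc1O | starting material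
2 | chlorotri(propan-2-yl)silane | CC(C)[Si](Cl)(C(C)C)C(C)C | starting material
3 | (4-bromo-2-methoxyphenoxy)tri(propan-2-yl)silane | COc1cc(Br)ccc1O[Si](C(C)C)(C(C)C)C(C)C | intermediate
4 | N,2-dimethoxy-N-methylacetamide | COCC(=O)N(C)OC | starting material
5 | {3-methoxy-4-[tri(propan-2-yl)silyloxy]phenyl}lithium (aryllithium) | [Li]c1ccc(O[Si](C(C)C)(C(C)C)C(C)C)c(OC)c1 | intermediate
6 | 2-methoxy-1-{3-methoxy-4-[tri(propan-2-yl)silyloxy]phenyl}ethan-1-one | COCC(=O)c1ccc(O[Si](C(C)C)(C(C)C)C(C)C)c(OC)c1 | intermediate
7 | (2E)-3-ethoxyprop-2-enoyl chloride | CCO/C=C/C(Cl)=O | starting material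
8 | (4E)-5-ethoxy-2-methoxy-1-{3-methoxy-4-[tri(propan-2-yl)silyloxy]phenyl}pent-4-ene-1,3-dione (racemic, enolisable) | CCO/C=C/C(=O)C(OC)C(=O)c1ccc(O[Si](C(C)C)(C(C)C)C(C)C)c(OC)c1 | intermediate
9 | 3-methoxy-2-{3-methoxy-4-[tri(propan-2-yl)silyloxy]phenyl}-4H-pyran-4-one | COc1cc(-c2occc(=O)c2OC)ccc1O[Si](C(C)C)(C(C)C)C(C)C | intermediate
10 | 3,4-di(propan-2-yloxy)cyclobut-3-ene-1,2-dione (diisopropyl squarate) | CC(C)OC1=C(OC(C)C)C(=O)C1=O | starting material
11 | 4-hydroxy-2,3-di(propan-2-yloxy)cyclobut-2-en-1-one (racemic) | CC(C)OC1=C(OC(C)C)C(O)C1=O | intermediate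
12 | 3-(propan-2-yloxy)cyclobut-3-ene-1,2-dione | CC(C)OC1=CC(=O)C1=O | intermediate
13 | 3-methylbut-2-en-1-ol (prenol) | CC(C)=CCO | starting material
14 | 3-[(3-methylbut-2-en-1-yl)oxy]cyclobut-3-ene-1,2-dione | CC(C)=CCOC1=CC(=O)C1=O | intermediate
15 | (5-methoxy-6-{3-methoxy-4-[tri(propan-2-yl)silyloxy]phenyl}-4-oxo-4H-pyran-2-yl)lithium (lithiopyranone) | [Li]c1cc(=O)c(OC)c(-c2ccc(O[Si](C(C)C)(C(C)C)C(C)C)c(OC)c2)o1 | intermediate
16 | 4-hydroxy-4-(5-methoxy-6-{3-methoxy-4-[tri(propan-2-yl)silyloxy]phenyl}-4-oxo-4H-pyran-2-yl)-3-[(3-methylbut-2-en-1-yl)oxy]cyclobut-2-en-1-one (racemic) | O=C1C=C(OCC=C(C)C)C1(O)c1cc(=O)c(OC)c(-c2ccc(O[Si](C(C)C)(C(C)C)C(C)C)c(OC)c2)o1 | intermediate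
17 | iodomethane | CI | starting material
18 | 4-methoxy-4-(5-methoxy-6-{3-methoxy-4-[tri(propan-2-yl)silyloxy]phenyl}-4-oxo-4H-pyran-2-yl)-3-[(3-methylbut-2-en-1-yl)oxy]cyclobut-2-en-1-one (racemic) | O=C1C=C(OCC=C(C)C)C1(OC)c1cc(=O)c(OC)c(-c2ccc(O[Si](C(C)C)(C(C)C)C(C)C)c(OC)c2)o1 | intermediate
19 | (3Z)-4-methoxy-4-(5-methoxy-6-{3-methoxy-4-[tri(propan-2-yl)silyloxy]phenyl}-4-oxo-4H-pyran-2-yl)-3-[(3-methylbut-2-en-1-yl)oxy]buta-1,3-dien-1-one (dienylketene) | O=C=C/C(OCC=C(C)C)=C(/OC)c1cc(=O)c(OC)c(-c2ccc(O[Si](C(C)C)(C(C)C)C(C)C)c(OC)c2)o1 | intermediate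
20 | 3,8-dimethoxy-2-{3-methoxy-4-[tri(propan-2-yl)silyloxy]phenyl}-7-[(3-methylbut-2-en-1-yl)oxy]-4aH-chromene-4,5-dione (racemic ring-fused dienone) | O=C1C=C(OCC=C(C)C)C(OC)=C2OC(c3ccc(O[Si](C(C)C)(C(C)C)C(C)C)c(OC)c3)=C(OC)C(=O)C12 | intermediate
21 | 5-hydroxy-3,8-dimethoxy-2-{3-methoxy-4-[tri(propan-2-yl)silyloxy]phenyl}-7-[(3-methylbut-2-en-1-yl)oxy]-4H-chromen-4-one | COc1cc(-c2oc3c(OC)c(OCC=C(C)C)cc(O)c3c(=O)c2OC)ccc1O[Si](C(C)C)(C(C)C)C(C)C | intermediate
22 | 5-hydroxy-2-(4-hydroxy-3-methoxyphenyl)-3,8-dimethoxy-7-[(3-methylbut-2-en-1-yl)oxy]-4H-chromen-4-one | COc1cc(-c2oc3c(OC)c(OCC=C(C)C)cc(O)c3c(=O)c2OC)ccc1O | target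

## Step count and risk

Total step count: 9 (steps 1–3 for the pyranone, steps 4–5 for the semisquarate, steps 6–9 for union, ring expansion and deprotection).
Longest linear sequence: 7 steps (1, 2, 3, 6, 7, 8, 9) from 4-bromo-2-methoxyphenol.

**Step 8 (key step).** The most likely failure is diversion of the pericyclic cascade by the prenyl group: a [3,3] shift of the prenyl vinyl ether in 18 or 19, or an intramolecular ketene–alkene cycloaddition, before the 6π closure onto the only weakly alkene-like pyranone bond. Inward rotation of OMe, which would lead to a furanone, is a smaller risk.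
Fallback (from 12 and 15, back at 21): the prenyl group is kept out of the thermal step and put on late. Lithiopyranone 15 would be added to the isopropyl semisquarate 12 to give the isopropoxy hydroxycyclobutenone F1, which would be methylated with 17 and Ag2O to the methyl ether F2 and heated in toluene to the 7-isopropoxyflavone F3. BCl3 in CH2Cl2 at −78 to 0 °C would cleave the isopropyl ether in preference to the methyl ethers and give the 5,7-diol F4. Prenyl bromide and K2CO3 in acetone would then alkylate the free 7-OH, the 5-OH being chelated and unreactive, and return to 21.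

**Step 6.** Several things may go wrong: deprotonation at pyranone C5 in place of C6, which would later give the ring-A isomer with inverted fusion; self-condensation of the lithiopyranone with unreacted 9; and conjugate attack on 14 in place of 1,2-addition.
Fallback (from 6, back at 15): the metalation site is fixed by construction. Ketone 6 would be acylated under the conditions of step 3 with 3,3-dichloroprop-2-enoyl chloride and cyclised with loss of HCl to the 6-chloropyranone F5. Stannylation with Me3Sn–SnMe3 and Pd(PPh3)4 (zerovalent palladium) in dioxane at 90 °C would give the 6-trimethylstannylpyranone F6. Tin–lithium exchange with MeLi in THF at −78 °C would then generate 15 at C6 only, which is added to 14 as in step 6.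

**Step 5.** The alkoxy exchange may stall at equilibrium, or the base may trigger addition at the carbonyl groups and ring cleavage of the strained dione.
Fallback (from 12, back at 14): exchange is replaced by hydrolysis and O-alkylation. 12 would be hydrolysed with aqueous HCl to semisquaric acid F7, and its silver salt, formed with Ag2O in MeCN in the dark, would be alkylated on oxygen with prenyl bromide to give 14.

**Step 3.** O-Acylation of the enolate may compete with C-acylation, and the acid-sensitive ethoxyvinyl ketone may polymerise before ring closure.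
Fallback (from 6, back at 9): the three carbons are added by aldol chemistry and a formamide acetal. The lithium enolate of 6 (LiHMDS, THF, −78 °C) would add to acetaldehyde to give the aldol F8 as a mixture of diastereomers, and the periodinane DMP would oxidise it to the methyl diketone F9. Me2NCH(OMe)2 in toluene at 80 °C would condense at the terminal methyl group, the central carbon being blocked by OMe, and give the enaminone F10. TFA would then close the ring with loss of dimethylamine to give 9.

## Further compounds

F1 | step 8 | 4-hydroxy-4-(5-methoxy-6-{3-methoxy-4-[tri(propan-2-yl)silyloxy]phenyl}-4-oxo-4H-pyran-2-yl)-3-(propan-2-yloxy)cyclobut-2-en-1-one (racemic) | O=C1C=C(OC(C)C)C1(O)c1cc(=O)c(OC)c(-c2ccc(O[Si](C(C)C)(C(C)C)C(C)C)c(OC)c2)o1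
F2 | step 8 | 4-methoxy-4-(5-methoxy-6-{3-methoxy-4-[tri(propan-2-yl)silyloxy]phenyl}-4-oxo-4H-pyran-2-yl)-3-(propan-2-yloxy)cyclobut-2-en-1-one (racemic) | O=C1C=C(OC(C)C)C1(OC)c1cc(=O)c(OC)c(-c2ccc(O[Si](C(C)C)(C(C)C)C(C)C)c(OC)c2)o1
F3 | step 8 | 5-hydroxy-3,8-dimethoxy-2-{3-methoxy-4-[tri(propan-2-yl)silyloxy]phenyl}-7-(propan-2-yloxy)-4H-chromen-4-one | COc1cc(-c2oc3c(OC)c(OC(C)C)cc(O)c3c(=O)c2OC)ccc1O[Si](C(C)C)(C(C)C)C(C)C
F4 | step 8 | 5,7-dihydroxy-3,8-dimethoxy-2-{3-methoxy-4-[tri(propan-2-yl)silyloxy]phenyl}-4H-chromen-4-one | COc1cc(-c2oc3c(OC)c(O)cc(O)c3c(=O)c2OC)ccc1O[Si](C(C)C)(C(C)C)C(C)C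
F5 | step 6 | 6-chloro-3-methoxy-2-{3-methoxy-4-[tri(propan-2-yl)silyloxy]phenyl}-4H-pyran-4-one | COc1cc(-c2oc(Cl)cc(=O)c2OC)ccc1O[Si](C(C)C)(C(C)C)C(C)C
F6 | step 6 | 3-methoxy-2-{3-methoxy-4-[tri(propan-2-yl)silyloxy]phenyl}-6-(trimethylstannyl)-4H-pyran-4-one | COc1cc(-c2oc([Sn](C)(C)C)cc(=O)c2OC)ccc1O[Si](C(C)C)(C(C)C)C(C)C
F7 | step 5 | 3-hydroxycyclobut-3-ene-1,2-dione (semisquaric acid) | O=C1C=C(O)C1=O
F8 | step 3 | 3-hydroxy-2-methoxy-1-{3-methoxy-4-[tri(propan-2-yl)silyloxy]phenyl}butan-1-one (racemic mixture of diastereomers) | CC(O)C(OC)C(=O)c1ccc(O[Si](C(C)C)(C(C)C)C(C)C)c(OC)c1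
F9 | step 3 | 2-methoxy-1-{3-methoxy-4-[tri(propan-2-yl)silyloxy]phenyl}butane-1,3-dione (racemic) | CC(=O)C(OC)C(=O)c1ccc(O[Si](C(C)C)(C(C)C)C(C)C)c(OC)c1
F10 | step 3 | (4E)-5-(dimethylamino)-2-methoxy-1-{3-methoxy-4-[tri(propan-2-yl)silyloxy]phenyl}pent-4-ene-1,3-dione (racemic) | CN(C)/C=C/C(=O)C(OC)C(=O)c1ccc(O[Si](C(C)C)(C(C)C)C(C)C)c(OC)c1
A1 | alternative 1 | 1-{2-hydroxy-3-methoxy-6-(methoxymethoxy)-4-[(3-methylbut-2-en-1-yl)oxy]phenyl}ethan-1-one | CC(=O)c1c(O)c(OC)c(OCC=C(C)C)cc1OCOC
A2 | alternative 1 | 3-methoxy-4-(methoxymethoxy)benzaldehyde | COCOc1ccc(C=O)cc1OC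
A3 | alternative 1 | (2E)-1-{2-hydroxy-3-methoxy-6-(methoxymethoxy)-4-[(3-methylbut-2-en-1-yl)oxy]phenyl}-3-[3-methoxy-4-(methoxymethoxy)phenyl]prop-2-en-1-one | COCOc1ccc(/C=C/C(=O)c2c(O)c(OC)c(OCC=C(C)C)cc2OCOC)cc1OC
A4 | alternative 1 | 3-hydroxy-8-methoxy-5-(methoxymethoxy)-2-[3-methoxy-4-(methoxymethoxy)phenyl]-7-[(3-methylbut-2-en-1-yl)oxy]-4H-chromen-4-one | COCOc1ccc(-c2oc3c(OC)c(OCC=C(C)C)cc(OCOC)c3c(=O)c2O)cc1OC
A5 | alternative 2 | pentacarbonyl[methoxy(5-methoxy-6-{3-methoxy-4-[tri(propan-2-yl)silyloxy]phenyl}-4-oxo-4H-pyran-2-yl)methylidene]chromium | COC(=[Cr])c1cc(=O)c(OC)c(-c2ccc(O[Si](C(C)C)(C(C)C)C(C)C)c(OC)c2)o1.[C-]#[O+].[C-]#[O+].[C-]#[O+].[C-]#[O+].[C-]#[O+]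
A6 | alternative 2 | 1-(ethynyloxy)-3-methylbut-2-ene | C#COCC=C(C)C
A7 | alternative 2 | 5-hydroxy-3,8-dimethoxy-2-{3-methoxy-4-[tri(propan-2-yl)silyloxy]phenyl}-6-[(3-methylbut-2-en-1-yl)oxy]-4H-chromen-4-one | COc1cc(-c2oc3c(OC)cc(OCC=C(C)C)c(O)c3c(=O)c2OC)ccc1O[Si](C(C)C)(C(C)C)C(C)C
A8 | alternative 3 | 2-methoxy-5-(methoxymethoxy)-3-[(3-methylbut-2-en-1-yl)oxy]-6-(trimethylsilyl)phenyl trifluoromethanesulfonate | COCOc1cc(OCC=C(C)C)c(OC)c(OS(=O)(=O)C(F)(F)F)c1[Si](C)(C)C
A9 | alternative 3 | 3-methoxy-6-(methoxymethoxy)-4-[(3-methylbut-2-en-1-yl)oxy]benzyne | COCOC1=CC(OCC=C(C)C)=C(OC)C#C1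
A10 | alternative 3 | 3-[3-methoxy-4-(methoxymethoxy)phenyl]prop-2-ynoic acid | COCOc1ccc(C#CC(=O)O)cc1OC
A11 | alternative 3 | 8-methoxy-5-(methoxymethoxy)-2-[3-methoxy-4-(methoxymethoxy)phenyl]-7-[(3-methylbut-2-en-1-yl)oxy]-4H-chromen-4-one | COCOc1ccc(-c2cc(=O)c3c(OCOC)cc(OCC=C(C)C)c(OC)c3o2)cc1OC
A12 | alternative 3 | 5-methoxy-8-(methoxymethoxy)-2-[3-methoxy-4-(methoxymethoxy)phenyl]-6-[(3-methylbut-2-en-1-yl)oxy]-4H-chromen-4-one | COCOc1ccc(-c2cc(=O)c3c(OC)c(OCC=C(C)C)cc(OCOC)c3o2)cc1OC
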